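## Structural features

Isodihydromaldoxin is a diaryl ether of two benzoic acid units and has no stereocentre. Ring A is a tetrasubstituted benzene with a methyl ester (C1), the ether oxygen (C2), a methoxy group (C3) and a free hydroxyl (C5). Ring B is pentasubstituted, with the ether oxygen (C1'), a methyl group (C3'), chlorine (C4'), a hydroxyl (C5') and a free carboxylic acid (C6'). The ether oxygen has three ortho substituents (CO2Me and OMe on ring A, CO2H on ring B), so joining two finished rings by an aryl–oxygen coupling would be the hard way to make it. Several groups must be told apart: one carboxyl is a methyl ester and the other is free, one phenol oxygen is methylated and two are free, and the chlorine must occupy one particular activated position of an orcinol-type ring. The fragile points are the methyl ester (hydrolysis), the aryl chloride (hydrogenolysis), the chelating salicylic acid unit of ring B and, in the intermediates, any β-aryloxy carbonyl arrangement, which can expel the aryloxide. The key step exploits the 1,3-relationship of the oxygens on C3 and C5 of ring A: the ring is a masked cyclohexane-1,3-dione whose C2 already carries the ether oxygen and whose C1 carries the ester, so C2–C3–C4 can come from the acetone part of a ring B aryloxyacetone and C1, C6 and C5 from a fumarate. The two stereocentres formed in that annulation (C1 and C2) are adjacent and both disappear on aromatization.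

## Logic of the disconnections

**16 back to 15 and 14.** The O–Si bond on the C5 oxygen is cut first (16 from 15), then the O–CH3 bond on the C5' oxygen together with the O–C(CH3)3 bond of the C6' carboxyl (15 from 14). This keeps the polar, chelating salicylic acid and the free phenol masked to the end, so every earlier intermediate is neutral and easy to purify. The forward steps must be chemoselective: the Lewis acid has to take the C5' methyl group, which is activated by chelation to the adjacent carbonyl, and spare the C3 methyl ether and the C1 methyl ester; the fluoride step must spare the methyl ester.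

**14 back to 13 and 12.** The O–CH3 bond at C3 and the O–Si bond at C5 are cut. The two hydroxyls of 12 emerge undifferentiated from the aromatization and differ only in their surroundings (C5–OH has two ortho hydrogens, C3–OH lies next to the aryloxy group). The gain is that 12 carries no protecting group on ring A at all. The forward silylation must therefore select the C5 hydroxyl on steric grounds before the C3 hydroxyl is methylated.

**12 back to 11.** Two hydrogens are returned to ring A (on C1 and C2), which reveals the resorcinol as a cyclohexane-1,3-dione. Ring A then becomes accessible by carbonyl condensation instead of arene substitution. The forward oxidation must not halogenate the electron-rich rings and must be faster than loss of the aryloxy group.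

**11 back to 8 and 9, through 10.** The C1–C2 bond and the C4–C5 bond are cut. C1–C2 is the bond of a 1,5-dicarbonyl relationship between C3 and C5 (a Michael retron) and C4–C5 closes a 1,3-dicarbonyl (a Claisen retron). The cut removes the whole of ring A, two C–C bonds and both stereocentres, and leaves an achiral ketone and a commodity diester; the hindered ether bond O–C2 is already present in 8. The forward step must use the oxygen-bearing methylene of 8 as Michael donor, must close the six-membered ring, and must leave the ring B ester untouched, which is why that ester is tert-butyl and flanked by two ortho substituents.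

**8 back to 6 and 7.** The O–CH2 bond is cut. The ring B oxygen is joined to sp3 carbon by simple alkylation, so no aryl–oxygen coupling is needed anywhere. The forward step only needs a base too weak to enolize the product toward its own ester.

**6 back to 5 and 3, through 4.** The bond between C6' and the carboxyl carbon is cut. C6' lies between two oxygens and is the natural site of directed lithiation, so the carboxyl can be added to a ring that already has all its other substituents. The phenol needs a protecting group that directs lithium and that comes off under conditions harmless to a tert-butyl ester; a tetrahydropyranyl acetal is chosen for that reason.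

**3 back to 2 and 1.** The acetal C–O bond and then the C4'–Cl bond are cut, leading to a commercial orcinol monomethyl ether in which the two ring B oxygens are already differentiated. The forward chlorination must go para to the free hydroxyl and not para to the methoxy group.

## Other disconnections considered

**Alternative 1:** The cut runs through ring B at C3'–C4' and C5'–C6'. In the forward step the 3-carboxylated 4-aryloxy-6-methyl-2-pyrone A2 is heated with the chloroketene acetal A3; an inverse-demand Diels–Alder adduct forms, and decarboxylative cycloreversion plus elimination of one methoxy group give the diaryl ether A1.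
- In its favour: the chlorine arrives in the dienophile, so its position follows from the polarity of the cycloaddition (CHCl carbon to the methyl-bearing pyrone terminus, acetal carbon to the ester-bearing one) and not from an electrophilic substitution. Ring B is delivered aromatic with no oxidation. The ether bond can be made by addition–elimination at C4 of a pyrone.
- Against it here: the aryloxy donor on C4 makes the pyrone a poorer electron-deficient diene, so prolonged heating would be needed, and A3 is prone to oligomerize or dehydrochlorinate under such conditions. The ring A phenol that must be attached is 2,6-disubstituted and needs its own synthesis with the C5 oxygen protected differently from the C3 methoxy group.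
- Comparison: on structure it is better than the chosen plan in placing chlorine and in avoiding an oxidation, and equal in forming the hindered ether without an aryl–oxygen coupling. On mechanism a pericyclic step with predictable regiochemistry is more foreseeable than an enolate cascade with competing pathways, once the partners exist. On step economy the total should be comparable and the longest linear sequence shorter through convergence, which is a point in its favour. The end game (Lewis acid removal of benzyl and methyl groups, no hydrogenolysis because of the C–Cl bond) is equal.

**Alternative 2:** The cut removes the O–C1' bond and the bond from C6' to the carboxyl carbon. In the forward step a fluoride source releases the ring B aryne from the silyl triflate A5 under an atmosphere of A7 (carbon dioxide); the phenoxide of A6 adds to C1' and the aryl anion on C6' is carboxylated, giving A4.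
- In its favour: the most hindered bond and the carboxyl group are made in one operation. The methoxy group next to the aryne supports the regiochemistry (nucleophile to the distal carbon, anion beside the inductively withdrawing oxygen). The acid arrives free, so no tert-butyl ester is needed, which is better than the chosen plan on that point.
- Against it here: phenoxides are modest aryne nucleophiles, and under A7 they are partly held as aryl carbonates. The aryl anion can be protonated before it is carboxylated. The phenoxide of A6 is 2,6-disubstituted. The ring A ester cannot be present because it would trap the aryl anion, so it must be added later by carbonylation of C–Br in the presence of C–Cl. A5 would be made from 2 in several steps and inherits the same chlorination question (equal).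
- Comparison: on structure it is more convergent (better). On mechanism three components must react in order with no selectivity enforced intramolecularly, whereas in the chosen plan the ether bond pre-exists and the ring closure is intramolecular. On step economy the total should be about equal, with a shorter longest linear sequence.

**Alternative 3:** The cut runs through ring B at C1'–C2' and C5'–C6'. In the forward step the aryloxypropiolate A9 and the vinylketene acetal A10 undergo a Diels–Alder reaction; elimination of the methoxy group and loss of the silyl group give A8 with the C5' hydroxyl free.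
- In its favour: methyl and chlorine are pre-placed in the diene. The C5' hydroxyl is obtained free and already distinguished from the other oxygens, so no late demethylation is needed (better than the chosen plan). No oxidation is required.
- Against it here: A9 is an ynol ether ester, sensitive and difficult to make from a hindered phenol that also carries an ester. Its aryloxy donor lowers its dienophilicity and weakens the polarization that controls regiochemistry. A10 must be made by γ-deprotonation and silylation of an α-chloro enoate and is labile to hydrolysis.
- Comparison: on structure it is equal or better (free C5' phenol, chlorine by construction). On mechanism it rests on two reactive partners that must survive heating, against one base-mediated cascade in the chosen plan. On step economy it is probably equal, but more of its steps lack close analogy.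

Key step: step 6

Assumptions (chemistry): 1, 7 and 9 are purchased; 3 and 5 are racemic at the acetal carbon; 11 is written as the diketo form of the racemic trans isomer (1R*,2S*), although it will be largely enolized.

## Route

Step 1
Reactants: 1 3-methoxy-5-methylphenol
Product: 2 4-chloro-3-methoxy-5-methylphenol
Conditions: SO2Cl2 (1.0 equiv), Ph2S (cat.), AlCl3 (cat.), CH2Cl2, 0 °C to rt
Reagents that add atoms: sulfuryl chloride, O=S(=O)(Cl)Cl
Why: Electrophilic aromatic chlorination; the bulky chlorosulfonium species formed from SO2Cl2 and the sulfide should attack para to the free hydroxyl (also ortho to the methoxy group), the carbon that becomes C4'. Attack para to the methoxy group is the expected minor path, and that isomer is removed here.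

Step 2
Reactants: 2 4-chloro-3-methoxy-5-methylphenol
Product: 3 2-(4-chloro-3-methoxy-5-methylphenoxy)oxane (racemic)
Conditions: 3,4-dihydro-2H-pyran (1.5 equiv), PPTS (cat.), CH2Cl2, rt
Reagents that add atoms: 3,4-dihydro-2H-pyran, C1CCOC=C1
Why: Acid-catalysed addition of the phenol to the enol ether gives the mixed acetal, which is inert to organolithium reagents and coordinates lithium. The acetal centre is racemic and is removed in step 4.

Step 3
Reactants: 3 2-(4-chloro-3-methoxy-5-methylphenoxy)oxane
Product: 5 tert-butyl 3-chloro-2-methoxy-4-methyl-6-(oxan-2-yloxy)benzoate (racemic), via aryllithium 4 (not isolated)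
Conditions: n-BuLi (1.2 equiv), THF, 0 °C; then Boc2O (1.5 equiv), −78 °C to rt
Reagents that add atoms: di-tert-butyl dicarbonate, CC(C)(C)OC(=O)OC(=O)OC(C)(C)C; n-butyllithium, [Li]CCCC (supplies the lithium of 4 only)
Why: Directed ortho-metalation: the hydrogen between the acetal oxygen and the methoxy oxygen is removed with both oxygens coordinating lithium, and acylation of the aryllithium by the dicarbonate gives the tert-butyl ester directly. The chlorine is meta to the lithiated carbon, so no aryne can form.

Step 4
Reactants: 5 tert-butyl 3-chloro-2-methoxy-4-methyl-6-(oxan-2-yloxy)benzoate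
Product: 6 tert-butyl 3-chloro-6-hydroxy-2-methoxy-4-methylbenzoate
Conditions: PPTS (10 mol%), MeOH, 45 °C
Reagents that add atoms: none
Why: Transacetalization to methanol under very mild acid frees the phenol. These conditions do not ionize a tert-butyl ester, which is the reason for choosing this acetal.

Step 5
Reactants: 6 tert-butyl 3-chloro-6-hydroxy-2-methoxy-4-methylbenzoate; 7 chloroacetone (1-chloropropan-2-one)
Product: 8 tert-butyl 3-chloro-2-methoxy-4-methyl-6-(2-oxopropoxy)benzoate
Conditions: 7 (1.3 equiv), K2CO3, KI (cat.), acetone, 55 °C
Reagents that add atoms: none
Why: Williamson ether synthesis (SN2) of the phenoxide with the activated α-chloro ketone under iodide catalysis. K2CO3 is too weak to form the ketone enolate that could cyclize onto the hindered ester.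

Step 6
Reactants: 8 tert-butyl 3-chloro-2-methoxy-4-methyl-6-(2-oxopropoxy)benzoate; 9 dimethyl fumarate (dimethyl (2E)-but-2-enedioate)
Product: 11 methyl (1R*,2S*)-2-[2-(tert-butoxycarbonyl)-4-chloro-3-methoxy-5-methylphenoxy]-3,5-dioxocyclohexane-1-carboxylate (racemic trans), via Michael adduct 10 (not isolated)
Conditions: 9 (1.1 equiv), THF, −20 °C; KOtBu (1.3 equiv, 1 M in THF) added last, −20 °C to rt; then cold 1 M HCl
Reagents that add atoms: none
Why: tert-Butoxide deprotonates 8 reversibly, and the enolate at the aryloxy-bearing methylene, the more stable one because of the inductive effect of the oxygen, adds to 9 in a Michael reaction that joins C2 to C1 and leaves the ester enolate of 10. Proton transfer (a six-membered intramolecular route from the methyl group is open) gives the methyl ketone enolate, whose carbon C4 attacks the distal ester carbonyl C5 in a Claisen condensation; loss of methoxide and deprotonation of the new 1,3-dione make the sequence irreversible. The closest known reaction type is the consecutive Michael–Claisen annulation of substituted acetones with α,β-unsaturated esters to cyclohexane-1,3-diones. Ring A closes in the 6-(enolendo)-exo-trig mode, whereas closure onto the nearer ester would be a 5-(enolendo)-exo-trig process that the geometry of the enolate disfavours. C1 and C2 are both epimerizable under the conditions (α to the ester and α to a ring carbonyl), so thermodynamic control should place the ester and the aryloxy group trans and equatorial; the product is racemic and both centres are erased in step 7. The step needs the Michael donor to be the OCH2 carbon and not the methyl group, which the higher acidity of the former secures, and it needs the enolates to ignore the ring B ester, which its tert-butyl group, its two ortho substituents and its lack of α-hydrogens secure. Having 9 in the flask before the base, a near-stoichiometric charge of base and a cold acidic quench are chosen to outrun the two side paths the substrate allows, five-membered acyl transfer to the ring B ester and β-elimination of the aryloxide from the C1 ester enolate of 10.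

Step 7
Reactants: 11 methyl (1R*,2S*)-2-[2-(tert-butoxycarbonyl)-4-chloro-3-methoxy-5-methylphenoxy]-3,5-dioxocyclohexane-1-carboxylate
Product: 12 methyl 2-[2-(tert-butoxycarbonyl)-4-chloro-3-methoxy-5-methylphenoxy]-3,5-dihydroxybenzoate
Conditions: DDQ (1.1 equiv), 1,4-dioxane, 80 °C
Reagents that add atoms: none
Why: Dehydrogenation of a cyclohexane-1,3-dione to a resorcinol by a high-potential quinone: hydride abstraction from C1 of the dienol gives a cation stabilized by both oxygens, and loss of the C2 proton gives the arene. No halogen electrophile is involved, so the electron-rich rings should not be halogenated.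

Step 8
Reactants: 12 methyl 2-[2-(tert-butoxycarbonyl)-4-chloro-3-methoxy-5-methylphenoxy]-3,5-dihydroxybenzoate
Product: 13 methyl 2-[2-(tert-butoxycarbonyl)-4-chloro-3-methoxy-5-methylphenoxy]-3-hydroxy-5-{[tri(propan-2-yl)silyl]oxy}benzoate
Conditions: TIPSCl (1.05 equiv), imidazole, CH2Cl2, 0 °C
Reagents that add atoms: chlorotri(propan-2-yl)silane, CC(C)[Si](Cl)(C(C)C)C(C)C
Why: Silylation of a phenol; the bulky silyl chloride should react only at the C5 hydroxyl, which has two ortho hydrogens, while the C3 hydroxyl is screened by the twisted ortho aryloxy group.

Step 9
Reactants: 13 methyl 2-[2-(tert-butoxycarbonyl)-4-chloro-3-methoxy-5-methylphenoxy]-3-hydroxy-5-{[tri(propan-2-yl)silyl]oxy}benzoate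
Product: 14 methyl 2-[2-(tert-butoxycarbonyl)-4-chloro-3-methoxy-5-methylphenoxy]-3-methoxy-5-{[tri(propan-2-yl)silyl]oxy}benzoate
Conditions: MeI (3 equiv), K2CO3, acetone, 40 °C
Reagents that add atoms: iodomethane, CI
Why: Williamson O-methylation of the only remaining acidic hydroxyl. The aryl triisopropylsilyl ether and both esters should tolerate K2CO3 in acetone.

Step 10
Reactants: 14 methyl 2-[2-(tert-butoxycarbonyl)-4-chloro-3-methoxy-5-methylphenoxy]-3-methoxy-5-{[tri(propan-2-yl)silyl]oxy}benzoate
Product: 15 3-chloro-2-hydroxy-6-(2-methoxy-6-(methoxycarbonyl)-4-{[tri(propan-2-yl)silyl]oxy}phenoxy)-4-methylbenzoic acid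
Conditions: BCl3 (4 equiv, 1 M in CH2Cl2), CH2Cl2, −78 to 0 °C; then H2O
Reagents that add atoms: none
Why: Lewis acid dealkylation: BCl3 ionizes the tert-butyl ester and, held in a six-membered chelate by the ring B carbonyl oxygen, cleaves the adjacent C5' methyl ether by chloride attack on the methyl group. The C3 methyl ether (no ortho carbonyl), the methyl ester and the hindered silyl ether should persist at or below 0 °C; any silyl ether lost here converges on the same final product.

Step 11
Reactants: 15 3-chloro-2-hydroxy-6-(2-methoxy-6-(methoxycarbonyl)-4-{[tri(propan-2-yl)silyl]oxy}phenoxy)-4-methylbenzoic acid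
Product: 16 3-chloro-2-hydroxy-6-[4-hydroxy-2-methoxy-6-(methoxycarbonyl)phenoxy]-4-methylbenzoic acid (isodihydromaldoxin)
Conditions: TBAF (3 equiv), THF, 0 °C; then 1 M HCl
Reagents that add atoms: none
Why: Fluoride-induced desilylation driven by the Si–F bond. Aryl silyl ethers cleave quickly at 0 °C, before the methyl ester can be affected, and acidification returns the free acid.

## Compound list

1 | 3-methoxy-5-methylphenol | COc1cc(C)cc(O)c1 | starting material
2 | 4-chloro-3-methoxy-5-methylphenol | COc1cc(O)cc(C)c1Cl | intermediate
3 | 2-(4-chloro-3-methoxy-5-methylphenoxy)oxane (racemic) | COc1cc(OC2CCCCO2)cc(C)c1Cl | intermediate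
4 | [3-chloro-2-methoxy-4-methyl-6-(oxan-2-yloxy)phenyl]lithium (racemic, not isolated) | [Li]c1c(OC)c(Cl)c(C)cc1OC1CCCCO1 | intermediate
5 | tert-butyl 3-chloro-2-methoxy-4-methyl-6-(oxan-2-yloxy)benzoate (racemic) | CC(C)(C)OC(=O)c1c(OC)c(Cl)c(C)cc1OC1CCCCO1 | intermediate
6 | tert-butyl 3-chloro-6-hydroxy-2-methoxy-4-methylbenzoate | CC(C)(C)OC(=O)c1c(OC)c(Cl)c(C)cc1O | intermediate
7 | chloroacetone (1-chloropropan-2-one) | CC(=O)CCl | starting material
8 | tert-butyl 3-chloro-2-methoxy-4-methyl-6-(2-oxopropoxy)benzoate | CC(=O)COc1cc(C)c(Cl)c(OC)c1C(=O)OC(C)(C)C | intermediate
9 | dimethyl fumarate (dimethyl (2E)-but-2-enedioate) | COC(=O)/C=C/C(=O)OC | starting material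
10 | dimethyl 2-{1-[2-(tert-butoxycarbonyl)-4-chloro-3-methoxy-5-methylphenoxy]-2-oxopropyl}butanedioate (diastereomer mixture, racemic, present as its potassium enolate, not isolated) | COC(=O)CC(C(=O)OC)C(Oc1cc(C)c(Cl)c(OC)c1C(=O)OC(C)(C)C)C(C)=O | intermediate
11 | methyl (1R*,2S*)-2-[2-(tert-butoxycarbonyl)-4-chloro-3-methoxy-5-methylphenoxy]-3,5-dioxocyclohexane-1-carboxylate (racemic trans, one enantiomer drawn) | COC(=O)[C@@H]1CC(=O)CC(=O)[C@H]1Oc1cc(C)c(Cl)c(OC)c1C(=O)OC(C)(C)C | intermediate
12 | methyl 2-[2-(tert-butoxycarbonyl)-4-chloro-3-methoxy-5-methylphenoxy]-3,5-dihydroxybenzoate | COC(=O)c1cc(O)cc(O)c1Oc1cc(C)c(Cl)c(OC)c1C(=O)OC(C)(C)C | intermediate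
13 | methyl 2-[2-(tert-butoxycarbonyl)-4-chloro-3-methoxy-5-methylphenoxy]-3-hydroxy-5-{[tri(propan-2-yl)silyl]oxy}benzoate | COC(=O)c1cc(O[Si](C(C)C)(C(C)C)C(C)C)cc(O)c1Oc1cc(C)c(Cl)c(OC)c1C(=O)OC(C)(C)C | intermediate
14 | methyl 2-[2-(tert-butoxycarbonyl)-4-chloro-3-methoxy-5-methylphenoxy]-3-methoxy-5-{[tri(propan-2-yl)silyl]oxy}benzoate | COC(=O)c1cc(O[Si](C(C)C)(C(C)C)C(C)C)cc(OC)c1Oc1cc(C)c(Cl)c(OC)c1C(=O)OC(C)(C)C | intermediate
15 | 3-chloro-2-hydroxy-6-(2-methoxy-6-(methoxycarbonyl)-4-{[tri(propan-2-yl)silyl]oxy}phenoxy)-4-methylbenzoic acid | COC(=O)c1cc(O[Si](C(C)C)(C(C)C)C(C)C)cc(OC)c1Oc1cc(C)c(Cl)c(O)c1C(=O)O | intermediate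
16 | 3-chloro-2-hydroxy-6-[4-hydroxy-2-methoxy-6-(methoxycarbonyl)phenoxy]-4-methylbenzoic acid (isodihydromaldoxin) | COC(=O)c1cc(O)cc(OC)c1Oc1cc(C)c(Cl)c(O)c1C(=O)O | target

## Step count and least certain steps

Total step count: 11. Longest linear sequence: 11 steps (1 to 16); 7 and 9 enter as purchased reagents.

**Step 6 (key step).** Three processes could divert it: acyl transfer from the ring B tert-butyl ester to the aryloxy-substituted enolate (a five-membered closure, well known for less hindered esters); β-elimination of the aryloxide once the C1 ester enolate of the open-chain adduct forms; and conjugate addition through the methyl carbon, which would give the regioisomeric dione. The first two arise because the same enolates needed for the annulation sit next to an electrophilic ester and β to a reasonable leaving group.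
The fallback sets out from 8 and returns at 12. It carries the ring B carboxyl through the base step as a carboxylate, which cannot be acylated and which turns the aryloxide into a dianionic, much poorer leaving group. CF3CO2H in CH2Cl2 cleaves the ester of 8 to 3-chloro-2-methoxy-4-methyl-6-(2-oxopropoxy)benzoic acid F1. Annulation with 9 (KOtBu, about 2.5 equiv, THF–DMF) should give racemic trans 3-chloro-2-methoxy-6-{[2-(methoxycarbonyl)-4,6-dioxocyclohexyl]oxy}-4-methylbenzoic acid F2. DDQ as in step 7 gives 3-chloro-6-[2,4-dihydroxy-6-(methoxycarbonyl)phenoxy]-2-methoxy-4-methylbenzoic acid F3. tert-Butyl 2,2,2-trichloroacetimidate without added acid, which alkylates carboxylic acids and leaves phenols, re-forms the ester and gives 12.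

**Step 1.** Chlorination para to the methoxy group (ortho to the hydroxyl) or double chlorination may compete, because three ring positions are activated by both oxygens.
The fallback does not use 1; it sets out from commercial 2-chloro-3-methylphenol F4 in its place and returns at 2. O-Methylation (MeI, K2CO3) gives 2-chloro-1-methoxy-3-methylbenzene F5. Iridium-catalysed C–H borylation ([Ir(OMe)(cod)]2, 4,4'-di-tert-butyl-2,2'-bipyridine, B2pin2) is sterically controlled and on a 1,2,3-trisubstituted benzene goes to the one C–H without an ortho substituent, giving 2-(4-chloro-3-methoxy-5-methylphenyl)-4,4,5,5-tetramethyl-1,3,2-dioxaborolane F6. Oxidation of the C–B bond (H2O2, NaOH) gives 2 with the chlorine position fixed by construction.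

**Step 7.** Hydride abstraction may be slow on this ester-substituted dione. On long heating the aryloxy group could be lost by elimination across C1–C2, which also aromatizes the ring, or the resorcinol product could be oxidized further.
The fallback sets out from 11 and returns at 12 with no new compound (F0). It replaces the quinone by a catalytic dehydrogenation through a carbon-bound palladium enolate (Pd(TFA)2, 2-(dimethylamino)pyridine, TsOH, O2, DMSO, 80 °C): divalent palladium binds C6, β-hydride elimination removes the C1 hydrogen, the dienone tautomerizes, and O2 reoxidizes the metal.

**Step 10.** BCl3 must be used in excess to ionize the tert-butyl ester and saturate the Lewis basic sites. This excess may start to cleave the C3 methyl ether or the methyl ester, and the tert-butyl cation may alkylate ring A.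
The fallback sets out from 14 and returns at 15, separating the two events. CF3CO2H in CH2Cl2 first removes the tert-butyl group as isobutene and gives 3-chloro-2-methoxy-6-(2-methoxy-6-(methoxycarbonyl)-4-{[tri(propan-2-yl)silyl]oxy}phenoxy)-4-methylbenzoic acid F7. Only the chelation-assisted demethylation then remains, run with a small excess of BCl3 at −78 °C (or with MgI2 in ether), to give 15.

## Further compounds

F1 | step 6 | 3-chloro-2-methoxy-4-methyl-6-(2-oxopropoxy)benzoic acid | CC(=O)COc1cc(C)c(Cl)c(OC)c1C(=O)O
F2 | step 6 | 3-chloro-2-methoxy-6-{[(1R*,2S*)-2-(methoxycarbonyl)-4,6-dioxocyclohexyl]oxy}-4-methylbenzoic acid (racemic trans, one enantiomer drawn) | COC(=O)[C@@H]1CC(=O)CC(=O)[C@H]1Oc1cc(C)c(Cl)c(OC)c1C(=O)O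
F3 | step 6 | 3-chloro-6-[2,4-dihydroxy-6-(methoxycarbonyl)phenoxy]-2-methoxy-4-methylbenzoic acid | COC(=O)c1cc(O)cc(O)c1Oc1cc(C)c(Cl)c(OC)c1C(=O)O
F4 | step 1 | 2-chloro-3-methylphenol | Cc1cccc(O)c1Cl
F5 | step 1 | 2-chloro-1-methoxy-3-methylbenzene | COc1cccc(C)c1Cl
F6 | step 1 | 2-(4-chloro-3-methoxy-5-methylphenyl)-4,4,5,5-tetramethyl-1,3,2-dioxaborolane | COc1cc(B2OC(C)(C)C(C)(C)O2)cc(C)c1Cl
F0 | step 7 | none | none
F7 | step 10 | 3-chloro-2-methoxy-6-(2-methoxy-6-(methoxycarbonyl)-4-{[tri(propan-2-yl)silyl]oxy}phenoxy)-4-methylbenzoic acid | COC(=O)c1cc(O[Si](C(C)C)(C(C)C)C(C)C)cc(OC)c1Oc1cc(C)c(Cl)c(OC)c1C(=O)O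
A1 | alternative 1 | benzyl 6-[4-(benzyloxy)-2-methoxy-6-(methoxycarbonyl)phenoxy]-3-chloro-2-methoxy-4-methylbenzoate | COC(=O)c1cc(OCc2ccccc2)cc(OC)c1Oc3cc(C)c(Cl)c(OC)c3C(=O)OCc4ccccc4
A2 | alternative 1 | benzyl 4-[4-(benzyloxy)-2-methoxy-6-(methoxycarbonyl)phenoxy]-6-methyl-2-oxo-2H-pyran-3-carboxylate | Cc1cc(Oc2c(OC)cc(OCc3ccccc3)cc2C(=O)OC)c(C(=O)OCc2ccccc2)c(=O)o1
A3 | alternative 1 | 2-chloro-1,1-dimethoxyethene | COC(OC)=CCl
A4 | alternative 2 | 6-[4-(benzyloxy)-2-bromo-6-methoxyphenoxy]-3-chloro-2-methoxy-4-methylbenzoic acid | COc1cc(OCc2ccccc2)cc(Br)c1Oc3cc(C)c(Cl)c(OC)c3C(=O)O
A5 | alternative 2 | 4-chloro-3-methoxy-5-methyl-2-(trimethylsilyl)phenyl trifluoromethanesulfonate | COc1c(Cl)c(C)cc(OS(=O)(=O)C(F)(F)F)c1[Si](C)(C)C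
A6 | alternative 2 | 4-(benzyloxy)-2-bromo-6-methoxyphenol | COc1cc(OCc2ccccc2)cc(Br)c1O
A7 | alternative 2 | carbon dioxide | O=C=O
A8 | alternative 3 | benzyl 6-[4-(benzyloxy)-2-methoxy-6-(methoxycarbonyl)phenoxy]-3-chloro-2-hydroxy-4-methylbenzoate | COC(=O)c1cc(OCc2ccccc2)cc(OC)c1Oc3cc(C)c(Cl)c(O)c3C(=O)OCc4ccccc4
A9 | alternative 3 | benzyl 3-[4-(benzyloxy)-2-methoxy-6-(methoxycarbonyl)phenoxy]prop-2-ynoate | COC(=O)c1cc(OCc2ccccc2)cc(OC)c1OC#CC(=O)OCc1ccccc1
A10 | alternative 3 | [(2-chloro-1-methoxy-3-methylbuta-1,3-dien-1-yl)oxy](trimethyl)silane (double-bond geometry not defined) | C=C(C)C(Cl)=C(OC)O[Si](C)(C)C
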